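**Retrosynthetic overview**

1. The target is (−)-epicatechin 3-O-gallate-(4β→6)-(−)-epicatechin 3-O-gallate-(4β→8)-(−)-epicatechin 3-O-gallate. Cut last: 21 benzyl ethers and 3 bromine caps (one hydrogenolysis), then the 4β→8 bond (AgBF4 on a C4 thioether) and the 4β→6 bond (BF3·OEt2 on a C4 ether, bromine caps steering attack to C6). Each flavan unit receives its gallate ester before coupling, one acylation per monomer, and the 3-O-acyl group directs each coupling anti.
2. All three flavan units come from one monomer, tetra-O-benzylepicatechin ← flavan-3-one (LiBH(s-Bu)3 sets C3) ← spiro-1,3-dithiane ← [3+3] annulation. Ring C is the only ring that is made (step 7); rings A and B are bought as arenes.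
3. Ring C is cut at O1–C8a and C3–C4. This gives (R)-aryl(1,3-dithian-2-yl)methanol (C2 from asymmetric transfer hydrogenation) and 2,4-bis(benzyloxy)-6-fluorobenzyl chloride.
4. Enabling feature: in ring C, O1–C2–C3 becomes a 1,3-O,C-dinucleophile once C3 is stored as a dithiane acyl anion. C4–C4a–C8a is the matching 1,3-dielectrophile, because C8a of ring A is ortho to the carbon that carries C4 and meta to both ring-A ether oxygens. The temporary thioketal ring leaves C3 without O or H, so only the six-membered ring can close and no flavene can form; step 8 removes it.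
5. Order: ring C → C3 ketone → 2,3-cis alcohol → C8 capping and C4 activation → gallate ester → C6 capping or C4 thioether → 4β→6 bond → 4β→8 bond → deprotection.

Key step: step 7

Assumption: methyl 3,4-bis(benzyloxy)benzoate and 3,4,5-tris(benzyloxy)benzoic acid are taken as catalogue compounds.

**Route**

Step 1
Reactants: 1 1,3,5-trifluorobenzene
Product: 2 1,3-bis(benzyloxy)-5-fluorobenzene
Conditions: BnOH (2.05 equiv), NaH (2.1 equiv), NMP, 0 → 90 °C
Reagents that add atoms: benzyl alcohol OCc1ccccc1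
Why: Twofold nucleophilic aromatic substitution (SNAr), in which each C–F carbon is activated by meta fluorines and the third substitution is much slower once two alkoxy groups are in place, so two equivalents of alkoxide should stop at the monofluoride.

Step 2
Reactants: 2 1,3-bis(benzyloxy)-5-fluorobenzene
Product: 4 2,4-bis(benzyloxy)-6-fluorobenzaldehyde, via aryl iminium chloride 3 (not isolated)
Conditions: POCl3, DMF, 0 → 70 °C; then ice–water
Reagents that add atoms: N,N-dimethylformamide CN(C)C=O; water O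
Why: Vilsmeier–Haack formylation, which should occur para to one benzyloxy group at the less hindered position next to fluorine and not between the two benzyloxy groups, placing CHO ortho to F as ring C requires.

Step 3
Reactants: 4 2,4-bis(benzyloxy)-6-fluorobenzaldehyde
Product: 5 [2,4-bis(benzyloxy)-6-fluorophenyl]methanol
Conditions: NaBH4, THF/MeOH, 0 °C
Reagents that add atoms: none
Why: Borohydride reduction of an aryl aldehyde, with no stereocenter formed and all ethers and the C–F bond inert.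

Step 4
Reactants: 5 [2,4-bis(benzyloxy)-6-fluorophenyl]methanol
Product: 6 1,5-bis(benzyloxy)-2-(chloromethyl)-3-fluorobenzene
Conditions: SOCl2, CH2Cl2, 0 °C; volatiles removed, used at once
Reagents that add atoms: thionyl chloride O=S(Cl)Cl
Why: Chlorination of an electron-rich benzylic alcohol through its chlorosulfite, with the chloride used directly because 2,4-dialkoxybenzyl halides self-alkylate on standing.

Step 5
Reactants: 7 1,3-dithiane; 8 methyl 3,4-bis(benzyloxy)benzoate
Product: 10 [3,4-bis(benzyloxy)phenyl](1,3-dithian-2-yl)methanone, via 2-lithio-1,3-dithiane 9 (not isolated)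
Conditions: 7 (2.2 equiv), n-BuLi (2.2 equiv), THF, −30 °C; 8, −78 → −20 °C; then H2O
Reagents that add atoms: none
Why: Corey–Seebach acylation of 2-lithio-1,3-dithiane with an ester, in which the second equivalent of anion deprotonates the acidic 2-acyl dithiane as it forms and so prevents over-addition.

Step 6
Reactants: 10 [3,4-bis(benzyloxy)phenyl](1,3-dithian-2-yl)methanone
Product: 11 (R)-[3,4-bis(benzyloxy)phenyl](1,3-dithian-2-yl)methanol
Conditions: RuCl(p-cymene)[(S,S)-TsDPEN] (cat.), HCO2H/Et3N (5:2), CH2Cl2, 25 °C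
Reagents that add atoms: none
Why: Noyori–Ikariya asymmetric transfer hydrogenation of an aryl ketone, in which the (S,S)-catalyst should place the aryl group as in the acetophenone model and give the carbinol that becomes C2 of the flavan (R, because the dithianyl carbon outranks the aryl carbon).

Step 7
Reactants: 11 (R)-[3,4-bis(benzyloxy)phenyl](1,3-dithian-2-yl)methanol; 6 1,5-bis(benzyloxy)-2-(chloromethyl)-3-fluorobenzene
Product: 14 (2R)-5,7-bis(benzyloxy)-2-[3,4-bis(benzyloxy)phenyl]spiro[chromane-3,2'-[1,3]dithiane], via dilithio dianion 12 (not isolated), via C-benzylated lithium alkoxide 13 (not isolated)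
Conditions: n-BuLi (2.1 equiv), THF, −30 °C; 6, −78 → −20 °C; then DMPU, 65 °C
Reagents that add atoms: none
Why: Proposed new method: two equivalents of n-BuLi should give the O,C-dilithio species 12 (a carbanion next to an oxide cannot eliminate, since oxide is no leaving group), and its soft dithiane carbanion is alkylated by the benzylic chloride 6 to form C3–C4 (SN2, as in Corey–Seebach alkylations), leaving the lithium alkoxide 13. On warming in DMPU the alkoxide adds to C8a and expels fluoride through a Meisenheimer anion (SNAr, as in known oxy-cyclisations of o-fluoroaryl alkanols to chromans), which closes ring C in the 6-exo-trig mode and forms O1–C8a. The closest known reaction type is the copper iodide (CuI)-catalysed or SNAr domino C-benzylation/O-arylation of 1,3-dicarbonyl compounds with 2-halobenzyl halides to 4H-chromenes; here a dianion replaces the enolate so that C2 stays sp3. No new stereocenter is formed, and C2 from step 6 is retained because it is never deprotonated and never carries a leaving group. The step needs C- before O-alkylation and six- not five-ring closure: the first follows from the far higher nucleophilicity of the carbanion, the second is secured by the thioketal, which leaves C3 without an oxygen nucleophile or a hydrogen, so neither a benzofuran closure nor elimination to a flavene nor a retro-oxa-Michael path exists. C8a is meta to both benzyloxy groups, so their lone pairs do not destabilise the Meisenheimer anion, and formation of lithium fluoride drives the closure.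

Step 8
Reactants: 14 (2R)-5,7-bis(benzyloxy)-2-[3,4-bis(benzyloxy)phenyl]spiro[chromane-3,2'-[1,3]dithiane]
Product: 15 (2R)-5,7-bis(benzyloxy)-2-[3,4-bis(benzyloxy)phenyl]chroman-3-one
Conditions: MeI (excess), CaCO3, MeCN/H2O, 45 °C
Reagents that add atoms: water O
Why: Alkylative hydrolysis of the 1,3-dithiane (S-methylation, then hydrolysis of the thionium ion), chosen because it does not oxidise the electron-rich arenes and the CaCO3 buffer keeps the medium neutral so that C2–H next to the new ketone should not epimerise.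

Step 9
Reactants: 15 (2R)-5,7-bis(benzyloxy)-2-[3,4-bis(benzyloxy)phenyl]chroman-3-one
Product: 16 (2R,3R)-5,7-bis(benzyloxy)-2-[3,4-bis(benzyloxy)phenyl]chroman-3-ol (5,7,3',4'-tetra-O-benzyl-(−)-epicatechin)
Conditions: LiBH(s-Bu)3, THF, −78 °C; then H2O
Reagents that add atoms: none
Why: Diastereoselective ketone reduction in which the bulky hydride adds on the face opposite the equatorial C2 aryl group and gives the axial 3-OH cis to that group (C3 set as R), the selectivity known for this flavan-3-one.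

Step 10
Reactants: 16 5,7,3',4'-tetra-O-benzyl-(−)-epicatechin
Product: 17 8-bromo-5,7,3',4'-tetra-O-benzyl-(−)-epicatechin
Conditions: NBS (1.0 equiv), CH2Cl2, −78 → 0 °C
Reagents that add atoms: N-bromosuccinimide O=C1CCC(=O)N1Br
Why: Electrophilic aromatic bromination, which goes to C8 of ring A in preference to the more hindered C6 as established for benzylated flavan-3-ols, and caps the position that would otherwise win every later Friedel–Crafts step.

Step 11
Reactants: 17 8-bromo-5,7,3',4'-tetra-O-benzyl-(−)-epicatechin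
Product: 18 8-bromo-4β-(2-ethoxyethoxy)-5,7,3',4'-tetra-O-benzyl-(−)-epicatechin (2,3-cis, 3,4-trans)
Conditions: DDQ (2 equiv), 2-ethoxyethanol, CH2Cl2, 25 °C
Reagents that add atoms: 2-ethoxyethanol CCOCCO
Why: DDQ oxidation of the benzylic C4–H to the C4 cation and capture by the alcohol anti to the 3-OH group, the known route to bromine-capped 4β-alkoxy electrophiles.

Step 12
Reactants: 19 3,4,5-tris(benzyloxy)benzoic acid
Product: 20 3,4,5-tris(benzyloxy)benzoyl chloride
Conditions: (COCl)2, DMF (cat.), CH2Cl2, 25 °C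
Reagents that add atoms: oxalyl chloride O=C(Cl)C(=O)Cl
Why: Acid chloride formation through the catalytic chloroiminium species, which benzyl ethers tolerate.

Step 13
Reactants: 18 8-bromo-4β-(2-ethoxyethoxy)-5,7,3',4'-tetra-O-benzyl-(−)-epicatechin; 20 3,4,5-tris(benzyloxy)benzoyl chloride
Product: 21 8-bromo-4β-(2-ethoxyethoxy)-5,7,3',4'-tetra-O-benzyl-(−)-epicatechin 3-O-[3,4,5-tris(benzyloxy)benzoate]
Conditions: 20 (1.5 equiv), DMAP, pyridine, CH2Cl2, 25 °C
Reagents that add atoms: none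
Why: DMAP-catalysed acylation (N-acylpyridinium transfer) of the single secondary 3-hydroxy group under basic conditions that leave the acid-labile C4 ether, the C3–O bond and hence all stereocenters intact.

Step 14
Reactants: 21 8-bromo-4β-(2-ethoxyethoxy)-5,7,3',4'-tetra-O-benzyl-(−)-epicatechin 3-O-[3,4,5-tris(benzyloxy)benzoate]
Product: 22 6,8-dibromo-4β-(2-ethoxyethoxy)-5,7,3',4'-tetra-O-benzyl-(−)-epicatechin 3-O-[3,4,5-tris(benzyloxy)benzoate]
Conditions: NBS (1.1 equiv), CH2Cl2, −20 → 25 °C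
Reagents that add atoms: N-bromosuccinimide O=C1CCC(=O)N1Br
Why: Electrophilic aromatic bromination at C6, the only free position of the phloroglucinol-type ring A and far more electron-rich than the catechol ring B or the ester-deactivated galloyl ring, so that this unit can later act only as an electrophile.

Step 15
Reactants: 21 8-bromo-4β-(2-ethoxyethoxy)-5,7,3',4'-tetra-O-benzyl-(−)-epicatechin 3-O-[3,4,5-tris(benzyloxy)benzoate]
Product: 23 8-bromo-4β-[(2,6-dimethylphenyl)sulfanyl]-5,7,3',4'-tetra-O-benzyl-(−)-epicatechin 3-O-[3,4,5-tris(benzyloxy)benzoate]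
Conditions: 2,6-dimethylbenzenethiol, BF3·OEt2, CH2Cl2, −78 → −30 °C
Reagents that add atoms: 2,6-dimethylbenzenethiol Cc1cccc(C)c1S
Why: Lewis-acid-mediated SN1 exchange at C4 (thiolysis type), in which the C4 cation is shielded on its α face by the participating 3-O-acyl group and the thiol enters anti to it (4β), installing a leaving group that tolerates BF3·OEt2 at low temperature but is released by AgBF4.

Step 16
Reactants: 22 6,8-dibromo-4β-(2-ethoxyethoxy)-5,7,3',4'-tetra-O-benzyl-(−)-epicatechin 3-O-[3,4,5-tris(benzyloxy)benzoate]; 23 8-bromo-4β-[(2,6-dimethylphenyl)sulfanyl]-5,7,3',4'-tetra-O-benzyl-(−)-epicatechin 3-O-[3,4,5-tris(benzyloxy)benzoate]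
Product: 24 [6,8-dibromo-tetra-O-benzylepicatechin 3-O-tri-O-benzylgallate]-(4β→6)-[8-bromo-4β-(2,6-dimethylphenylsulfanyl)-tetra-O-benzylepicatechin 3-O-tri-O-benzylgallate]
Conditions: BF3·OEt2, CH2Cl2, −78 → −30 °C
Reagents that add atoms: none
Why: Friedel–Crafts-type flavan coupling with orthogonal activation, in which BF3·OEt2 ionises only the C4 ether of 22 and C6 of 23 (C8 is capped) attacks the cation anti to the participating 3-O-acyl group, setting the 4β→6 bond.

Step 17
Reactants: 16 5,7,3',4'-tetra-O-benzyl-(−)-epicatechin; 20 3,4,5-tris(benzyloxy)benzoyl chloride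
Product: 25 5,7,3',4'-tetra-O-benzyl-(−)-epicatechin 3-O-[3,4,5-tris(benzyloxy)benzoate]
Conditions: 20 (1.5 equiv), DMAP, pyridine, CH2Cl2, 25 °C
Reagents that add atoms: none
Why: DMAP-catalysed acylation (N-acylpyridinium transfer) of the axial 3-hydroxy group of the benzylated flavan-3-ol, a reaction type well established for epicatechin gallate esters, with the C3–O bond and the configuration untouched.

Step 18
Reactants: 24 the 4β→6 dimer bis-gallate thioether; 25 5,7,3',4'-tetra-O-benzyl-(−)-epicatechin 3-O-[3,4,5-tris(benzyloxy)benzoate]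
Product: 26 [6,8-dibromo-tetra-O-benzylepicatechin 3-O-tri-O-benzylgallate]-(4β→6)-[8-bromo-tetra-O-benzylepicatechin 3-O-tri-O-benzylgallate]-(4β→8)-[tetra-O-benzylepicatechin 3-O-tri-O-benzylgallate]
Conditions: AgBF4 (2 equiv), 2,6-di-tert-butylpyridine, 25 (3 equiv), CH2Cl2, −40 → 0 °C
Reagents that add atoms: none
Why: Thiophilic activation in which AgBF4 removes the arylthio group and C8 of 25, the most nucleophilic free position, attacks the middle-unit C4 cation anti to its 3-O-acyl group (4β→8), while the dimer cannot self-condense because all its ring-A positions are substituted.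

Step 19
Reactants: 26 the fully protected trimer tris-gallate
Product: 27 (−)-epicatechin 3-O-gallate-(4β→6)-(−)-epicatechin 3-O-gallate-(4β→8)-(−)-epicatechin 3-O-gallate (target)
Conditions: H2 (1 atm), Pd(OH)2/C, Et3N (3 equiv), THF/MeOH/H2O, 25 °C
Reagents that add atoms: none
Why: Global hydrogenolysis that cleaves all twenty-one O-benzyl bonds and the three aryl C–Br caps, while the gallate esters and the acid-labile interflavan bonds survive the amine-buffered neutral medium.

**Compound list**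

1 | 1,3,5-trifluorobenzene | Fc1cc(F)cc(F)c1 | starting material
2 | 1,3-bis(benzyloxy)-5-fluorobenzene | Fc1cc(OCc2ccccc2)cc(OCc2ccccc2)c1 | intermediate
3 | [2,4-bis(benzyloxy)-6-fluorobenzylidene]dimethyliminium chloride | C[N+](C)=Cc1c(F)cc(OCc2ccccc2)cc1OCc1ccccc1.[Cl-] | intermediate
4 | 2,4-bis(benzyloxy)-6-fluorobenzaldehyde | O=Cc1c(F)cc(OCc2ccccc2)cc1OCc1ccccc1 | intermediate
5 | [2,4-bis(benzyloxy)-6-fluorophenyl]methanol | OCc1c(F)cc(OCc2ccccc2)cc1OCc1ccccc1 | intermediate
6 | 1,5-bis(benzyloxy)-2-(chloromethyl)-3-fluorobenzene | ClCc1c(F)cc(OCc2ccccc2)cc1OCc1ccccc1 | intermediate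
7 | 1,3-dithiane | C1CSCSC1 | starting material
8 | methyl 3,4-bis(benzyloxy)benzoate | COC(=O)c1ccc(OCc2ccccc2)c(OCc2ccccc2)c1 | starting material
9 | 2-lithio-1,3-dithiane | [Li]C1SCCCS1 | intermediate
10 | [3,4-bis(benzyloxy)phenyl](1,3-dithian-2-yl)methanone | O=C(C1SCCCS1)c1ccc(OCc2ccccc2)c(OCc2ccccc2)c1 | intermediate
11 | (R)-[3,4-bis(benzyloxy)phenyl](1,3-dithian-2-yl)methanol | S1CCCSC1[C@@H](c1ccc(OCc2ccccc2)c(OCc2ccccc2)c1)O | intermediate
12 | lithium (R)-[3,4-bis(benzyloxy)phenyl](2-lithio-1,3-dithian-2-yl)methanolate | S1CCCS[C-]1[C@@H](c1ccc(OCc2ccccc2)c(OCc2ccccc2)c1)[O-].[Li+].[Li+] | intermediate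
13 | lithium (R)-[3,4-bis(benzyloxy)phenyl]{2-[2,4-bis(benzyloxy)-6-fluorobenzyl]-1,3-dithian-2-yl}methanolate | Fc1cc(OCc2ccccc2)cc(OCc2ccccc2)c1CC1(SCCCS1)[C@@H](c1ccc(OCc2ccccc2)c(OCc2ccccc2)c1)[O-].[Li+] | intermediate
14 | (2R)-5,7-bis(benzyloxy)-2-[3,4-bis(benzyloxy)phenyl]spiro[chromane-3,2'-[1,3]dithiane] | C1C2(SCCCS2)[C@@H](c2ccc(OCc3ccccc3)c(OCc3ccccc3)c2)Oc2cc(OCc3ccccc3)cc(OCc3ccccc3)c21 | intermediate
15 | (2R)-5,7-bis(benzyloxy)-2-[3,4-bis(benzyloxy)phenyl]chroman-3-one | O=C1Cc2c(OCc3ccccc3)cc(OCc3ccccc3)cc2O[C@@H]1c1ccc(OCc2ccccc2)c(OCc2ccccc2)c1 | intermediate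
16 | 5,7,3',4'-tetra-O-benzyl-(−)-epicatechin | O[C@@H]1Cc2c(OCc3ccccc3)cc(OCc3ccccc3)cc2O[C@@H]1c1ccc(OCc2ccccc2)c(OCc2ccccc2)c1 | intermediate
17 | 8-bromo-5,7,3',4'-tetra-O-benzyl-(−)-epicatechin | O[C@@H]1Cc2c(OCc3ccccc3)cc(OCc3ccccc3)c(Br)c2O[C@@H]1c1ccc(OCc2ccccc2)c(OCc2ccccc2)c1 | intermediate
18 | 8-bromo-4β-(2-ethoxyethoxy)-5,7,3',4'-tetra-O-benzyl-(−)-epicatechin | O[C@@H]1[C@@H](OCCOCC)c2c(OCc3ccccc3)cc(OCc3ccccc3)c(Br)c2O[C@@H]1c1ccc(OCc2ccccc2)c(OCc2ccccc2)c1 | intermediate
19 | 3,4,5-tris(benzyloxy)benzoic acid | OC(=O)c1cc(OCc2ccccc2)c(OCc2ccccc2)c(OCc2ccccc2)c1 | starting material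
20 | 3,4,5-tris(benzyloxy)benzoyl chloride | ClC(=O)c1cc(OCc2ccccc2)c(OCc2ccccc2)c(OCc2ccccc2)c1 | intermediate
21 | 8-bromo-4β-(2-ethoxyethoxy)-5,7,3',4'-tetra-O-benzyl-(−)-epicatechin 3-O-[3,4,5-tris(benzyloxy)benzoate] | O=C(O[C@@H]1[C@@H](OCCOCC)c2c(OCc3ccccc3)cc(OCc3ccccc3)c(Br)c2O[C@@H]1c1ccc(OCc2ccccc2)c(OCc2ccccc2)c1)c1cc(OCc2ccccc2)c(OCc2ccccc2)c(OCc2ccccc2)c1 | intermediate
22 | 6,8-dibromo-4β-(2-ethoxyethoxy)-5,7,3',4'-tetra-O-benzyl-(−)-epicatechin 3-O-[3,4,5-tris(benzyloxy)benzoate] | O=C(O[C@@H]1[C@@H](OCCOCC)c2c(OCc3ccccc3)c(Br)c(OCc3ccccc3)c(Br)c2O[C@@H]1c1ccc(OCc2ccccc2)c(OCc2ccccc2)c1)c1cc(OCc2ccccc2)c(OCc2ccccc2)c(OCc2ccccc2)c1 | intermediate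
23 | 8-bromo-4β-[(2,6-dimethylphenyl)sulfanyl]-5,7,3',4'-tetra-O-benzyl-(−)-epicatechin 3-O-[3,4,5-tris(benzyloxy)benzoate] | O=C(O[C@@H]1[C@@H](Sc2c(C)cccc2C)c2c(OCc3ccccc3)cc(OCc3ccccc3)c(Br)c2O[C@@H]1c1ccc(OCc2ccccc2)c(OCc2ccccc2)c1)c1cc(OCc2ccccc2)c(OCc2ccccc2)c(OCc2ccccc2)c1 | intermediate
24 | [6,8-dibromo-tetra-O-benzylepicatechin 3-O-tri-O-benzylgallate]-(4β→6)-[8-bromo-4β-(2,6-dimethylphenylsulfanyl)-tetra-O-benzylepicatechin 3-O-tri-O-benzylgallate] | O=C(O[C@@H]1[C@@H](c2c(OCc4ccccc4)c(Br)c3c(c2OCc2ccccc2)[C@H](Sc2c(C)cccc2C)[C@@H](OC(=O)c2cc(OCc4ccccc4)c(OCc4ccccc4)c(OCc4ccccc4)c2)[C@@H](c2ccc(OCc4ccccc4)c(OCc4ccccc4)c2)O3)c2c(OCc3ccccc3)c(Br)c(OCc3ccccc3)c(Br)c2O[C@@H]1c1ccc(OCc2ccccc2)c(OCc2ccccc2)c1)c1cc(OCc2ccccc2)c(OCc2ccccc2)c(OCc2ccccc2)c1 | intermediate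
25 | 5,7,3',4'-tetra-O-benzyl-(−)-epicatechin 3-O-[3,4,5-tris(benzyloxy)benzoate] | O=C(O[C@@H]1Cc2c(OCc3ccccc3)cc(OCc3ccccc3)cc2O[C@@H]1c1ccc(OCc2ccccc2)c(OCc2ccccc2)c1)c1cc(OCc2ccccc2)c(OCc2ccccc2)c(OCc2ccccc2)c1 | intermediate
26 | [6,8-dibromo-tetra-O-benzylepicatechin 3-O-tri-O-benzylgallate]-(4β→6)-[8-bromo-tetra-O-benzylepicatechin 3-O-tri-O-benzylgallate]-(4β→8)-[tetra-O-benzylepicatechin 3-O-tri-O-benzylgallate] | O=C(O[C@@H]1[C@@H](c2c(OCc4ccccc4)c(Br)c3c(c2OCc2ccccc2)[C@H](c2c(OCc5ccccc5)cc(OCc5ccccc5)c4c2O[C@H](c2ccc(OCc5ccccc5)c(OCc5ccccc5)c2)[C@H](OC(=O)c2cc(OCc5ccccc5)c(OCc5ccccc5)c(OCc5ccccc5)c2)C4)[C@@H](OC(=O)c2cc(OCc4ccccc4)c(OCc4ccccc4)c(OCc4ccccc4)c2)[C@@H](c2ccc(OCc4ccccc4)c(OCc4ccccc4)c2)O3)c2c(OCc3ccccc3)c(Br)c(OCc3ccccc3)c(Br)c2O[C@@H]1c1ccc(OCc2ccccc2)c(OCc2ccccc2)c1)c1cc(OCc2ccccc2)c(OCc2ccccc2)c(OCc2ccccc2)c1 | intermediate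
27 | (−)-epicatechin 3-O-gallate-(4β→6)-(−)-epicatechin 3-O-gallate-(4β→8)-(−)-epicatechin 3-O-gallate (CNP0183218.1) | O=C(O[C@@H]1[C@@H](c2c(O)cc3c(c2O)[C@H](c2c(O)cc(O)c4c2O[C@H](c2ccc(O)c(O)c2)[C@H](OC(=O)c2cc(O)c(O)c(O)c2)C4)[C@@H](OC(=O)c2cc(O)c(O)c(O)c2)[C@@H](c2ccc(O)c(O)c2)O3)c2c(O)cc(O)cc2O[C@@H]1c1ccc(O)c(O)c1)c1cc(O)c(O)c(O)c1 | target

**Step count and risks**

Total step count: 19. Longest linear sequence: 14 steps (steps 1, 2, 3, 4, 7, 8, 9, 10, 11, 13, 14, 16, 18, 19).

Steps most likely to fail: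

Step 7 (Proposed new method). The second lithiation next to the alkoxide may be incomplete or may compete with metalation of benzyl ether CH2 groups. O-benzylation may compete with C-benzylation. Fluoride displacement on a ring without an electron-withdrawing group may be slow, and reversible retro-addition of the hindered alkoxide at 65 °C could erode the C2 configuration. The fallback builds the same bonds stepwise with known reactions. It sets out from 10 and 6: the sodium enolate of 10 (NaH, DMF, 0 °C) is C-benzylated with 6 to give [3,4-bis(benzyloxy)phenyl]{2-[2,4-bis(benzyloxy)-6-fluorobenzyl]-1,3-dithian-2-yl}methanone F1. Oxazaborolidine-catalysed reduction with BH3·THF (CBS, catalyst antipode chosen for the R carbinol) should give (R)-[3,4-bis(benzyloxy)phenyl]{2-[2,4-bis(benzyloxy)-6-fluorobenzyl]-1,3-dithian-2-yl}methanol F2. Its potassium alkoxide (KOt-Bu, DMF, 60 °C) closes the pyran by SNAr, and the route is rejoined at 14.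

Step 16. BF3·OEt2 may ionise the arylthio group of 23 prematurely (self-condensation), or ionisation of the acylated, doubly brominated ether and attack by the hindered, bromine-deactivated C6 may be too slow. The fallback reverses the orthogonal pair. It sets out from 22: thiol exchange as in step 15 gives 6,8-dibromo-4β-[(2,6-dimethylphenyl)sulfanyl]-5,7,3',4'-tetra-O-benzyl-(−)-epicatechin 3-O-[3,4,5-tris(benzyloxy)benzoate] F3. Activation of F3 with AgBF4 and 2,6-di-tert-butylpyridine in the presence of 21, whose C4 ether is inert to silver, should give the 4β→6 dimer bis-gallate carrying a 4β-(2-ethoxyethoxy) group on the lower unit F4. BF3·OEt2 and 25 then give the protected trimer, and the route is rejoined at 26.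

Step 18. The acylated nucleophile 25 may be too unreactive or too hindered to capture the congested middle-unit cation, or attack may be divided between C8 and C6. The fallback couples first and acylates afterwards. It sets out from 24 and 16: AgBF4-mediated coupling of 24 with the more nucleophilic free alcohol 16 (2,6-di-tert-butylpyridine, CH2Cl2) should give the protected trimer bis-gallate with a free 3-hydroxy group on the lower unit F5. Acylation of this single, unhindered terminal hydroxyl with 20 (DMAP, pyridine) rejoins the route at 26.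

**Further compounds**

F1 | step 7 | [3,4-bis(benzyloxy)phenyl]{2-[2,4-bis(benzyloxy)-6-fluorobenzyl]-1,3-dithian-2-yl}methanone | O=C(c1ccc(OCc2ccccc2)c(OCc2ccccc2)c1)C1(Cc2c(F)cc(OCc3ccccc3)cc2OCc2ccccc2)SCCCS1
F2 | step 7 | (R)-[3,4-bis(benzyloxy)phenyl]{2-[2,4-bis(benzyloxy)-6-fluorobenzyl]-1,3-dithian-2-yl}methanol | Fc1cc(OCc2ccccc2)cc(OCc2ccccc2)c1CC1(SCCCS1)[C@@H](c1ccc(OCc2ccccc2)c(OCc2ccccc2)c1)O
F3 | step 16 | 6,8-dibromo-4β-[(2,6-dimethylphenyl)sulfanyl]-5,7,3',4'-tetra-O-benzyl-(−)-epicatechin 3-O-[3,4,5-tris(benzyloxy)benzoate] | O=C(O[C@@H]1[C@@H](Sc2c(C)cccc2C)c2c(OCc3ccccc3)c(Br)c(OCc3ccccc3)c(Br)c2O[C@@H]1c1ccc(OCc2ccccc2)c(OCc2ccccc2)c1)c1cc(OCc2ccccc2)c(OCc2ccccc2)c(OCc2ccccc2)c1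
F4 | step 16 | [6,8-dibromo-tetra-O-benzylepicatechin 3-O-tri-O-benzylgallate]-(4β→6)-[8-bromo-4β-(2-ethoxyethoxy)-tetra-O-benzylepicatechin 3-O-tri-O-benzylgallate] | O=C(O[C@@H]1[C@@H](c2c(OCc4ccccc4)c(Br)c3c(c2OCc2ccccc2)[C@H](OCCOCC)[C@@H](OC(=O)c2cc(OCc4ccccc4)c(OCc4ccccc4)c(OCc4ccccc4)c2)[C@@H](c2ccc(OCc4ccccc4)c(OCc4ccccc4)c2)O3)c2c(OCc3ccccc3)c(Br)c(OCc3ccccc3)c(Br)c2O[C@@H]1c1ccc(OCc2ccccc2)c(OCc2ccccc2)c1)c1cc(OCc2ccccc2)c(OCc2ccccc2)c(OCc2ccccc2)c1
F5 | step 18 | [6,8-dibromo-tetra-O-benzylepicatechin 3-O-tri-O-benzylgallate]-(4β→6)-[8-bromo-tetra-O-benzylepicatechin 3-O-tri-O-benzylgallate]-(4β→8)-[tetra-O-benzylepicatechin] with the lower 3-hydroxy group free | O=C(O[C@@H]1[C@@H](c2c(OCc4ccccc4)c(Br)c3c(c2OCc2ccccc2)[C@H](c2c(OCc5ccccc5)cc(OCc5ccccc5)c4c2O[C@H](c2ccc(OCc5ccccc5)c(OCc5ccccc5)c2)[C@H](O)C4)[C@@H](OC(=O)c2cc(OCc4ccccc4)c(OCc4ccccc4)c(OCc4ccccc4)c2)[C@@H](c2ccc(OCc4ccccc4)c(OCc4ccccc4)c2)O3)c2c(OCc3ccccc3)c(Br)c(OCc3ccccc3)c(Br)c2O[C@@H]1c1ccc(OCc2ccccc2)c(OCc2ccccc2)c1)c1cc(OCc2ccccc2)c(OCc2ccccc2)c(OCc2ccccc2)c1
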